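The cyclobutane (C1–C4 as in the SMILES; aryl on C1/C3, acyl on C2/C4) is disconnected at C4–C1. The feature exploited is its 1,3-diacyl pattern: ring carbons C3, C4, C5 and C6 of methyl coumalate are C4, C3, C2 and C1, with the lactone carbonyl on C4 and the ester on C2. One photochemical disrotatory 4π-electrocyclisation forms C4–C1, closes the carbocycle and gives a cis-fused cyclobutene β-lactone whose allylic C1–O bond relays all later stereochemistry. The precursor is the flat, commercial 2-pyrone itself. The aryl groups follow by anti-SN2′ cuprate opening (C3) and amide-directed C–H arylation (C1).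

Key step: step 1

Remark on the chemistry: the target has a centre of inversion (C1-aryl and C4-acyl on one face, C2-acyl and C3-aryl on the other, the α-truxillic pattern), so it is achiral and has no enantiomer; chiral intermediates are therefore racemic, each SMILES shows one enantiomer, and C1–C4 always mean target numbering.

Step 1
Reactants: 1 methyl coumalate
Product: 2 methyl 3-oxo-2-oxabicyclo[2.2.0]hex-5-ene-6-carboxylate (racemic, cis-fused)
Conditions: hν (medium-pressure Hg lamp, Pyrex, λ > 290 nm), degassed CH2Cl2 (0.05 M), 0–5 °C; concentrated cold to a stock solution, never to dryness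
Reagents that add atoms: none
Why: Direct (singlet π,π*) excitation of the 2-pyrone triggers a disrotatory 4π-electrocyclisation of the diene C3=C4–C5=C6, which forms the σ bond between pyrone C3 and C6 (C4–C1 of the target). This is the known photochemical valence isomerisation of 2-pyrones, methyl coumalate included, to 2-oxabicyclo[2.2.0]hex-5-en-3-ones. The cyclobutene ring closes in the photochemically allowed disrotatory 4π-electrocyclic mode, and the six-membered lactone is thereby contracted to the β-lactone. Both new stereocentres, the bridgeheads C4 and C1, are fixed relative to each other by the disrotatory motion and by the fact that a bicyclo[2.2.0] frame can only be cis-fused; absolute control is not needed because the target is achiral. The step needs unimolecular closure to win over photodimerisation, over trapping of the ring-opened ketene and over secondary photolysis with loss of CO2, and this is secured by dilution, an aprotic non-nucleophilic solvent and the Pyrex cut-off, behind which the simple enoate chromophore of 2 no longer absorbs. Irradiation and storage at or below 5 °C suppress thermal reversion to 1.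

Step 2
Reactants: 2 methyl 3-oxo-2-oxabicyclo[2.2.0]hex-5-ene-6-carboxylate; 3 4-bromo-1,2-dimethoxybenzene
Product: 6 rac-trans-4-(3,4-dimethoxyphenyl)-3-(methoxycarbonyl)cyclobut-2-ene-1-carboxylic acid (C3-aryl trans to C4-CO2H, alkene C1=C2), via 3,4-dimethoxyphenyllithium 4 (not isolated), via lithium bis(3,4-dimethoxyphenyl)cuprate 5 (not isolated)
Conditions: 3 (2.1 equiv), n-BuLi, THF, −78 °C; CuBr·SMe2 (1.05 equiv), −78 → −30 °C; cuprate cannulated into 2, THF/CH2Cl2, −78 °C; cold 1 M HCl; NaHCO3/HCl acid–base extraction at ≤ 0 °C; EtOAc solution used at once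
Reagents that add atoms: none
Why: Anti-SN2′ opening of a vinyl-substituted β-lactone by a lithium diarylcuprate, known for 2-oxabicyclo[2.2.0]hex-5-en-3-ones and here reinforced by the enoate (C3 is both the SN2′ terminus and the β-carbon): copper attacks C3 on the convex face, anti to the C1–O bond, so the aryl ends trans to the C4 carboxyl, and strain-driven departure of the carboxylate shifts the alkene to C1=C2.

Step 3
Reactants: 6 rac-trans-4-(3,4-dimethoxyphenyl)-3-(methoxycarbonyl)cyclobut-2-ene-1-carboxylic acid
Product: 7 rac-2-(3,4-dimethoxyphenyl)-3-(methoxycarbonyl)cyclobutane-1-carboxylic acid (C3-aryl trans to C4-CO2H, C2-CO2Me cis to C3-aryl, C1 = CH2)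
Conditions: H2 (1 atm), 5% Pt/C, EtOAc, 0 °C
Reagents that add atoms: none
Why: Heterogeneous syn-hydrogenation of a strained trisubstituted cyclobutene: the C3 aryl flanks the ester-bearing C2 and blocks its face, so the catalyst should bind the face that carries only the small, surface-anchoring C4 carboxyl, hydrogen enters C2 from there and the ester is turned cis to the aryl, while Pt (little alkene migration) and 0 °C keep C3 intact and outrun conrotatory ring opening.

Step 4
Reactants: 7 rac-2-(3,4-dimethoxyphenyl)-3-(methoxycarbonyl)cyclobutane-1-carboxylic acid; 8 2-(methylsulfanyl)aniline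
Product: 9 rac-methyl 2-(3,4-dimethoxyphenyl)-3-{[2-(methylsulfanyl)phenyl]carbamoyl}cyclobutane-1-carboxylate (ester cis to aryl, amide trans to aryl)
Conditions: EDC·HCl, CH2Cl2, 0 °C → rt
Reagents that add atoms: none
Why: Carbodiimide amide coupling that installs an N,S-bidentate directing group; no stereocentre is formed and C4, whose acyl group is already trans to the neighbouring aryl, has no drive to epimerise.

Step 5
Reactants: 9 rac-methyl 2-(3,4-dimethoxyphenyl)-3-{[2-(methylsulfanyl)phenyl]carbamoyl}cyclobutane-1-carboxylate; 10 4-iodo-1,2-dimethoxybenzene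
Product: 11 rac-methyl 2,4-bis(3,4-dimethoxyphenyl)-3-{[2-(methylsulfanyl)phenyl]carbamoyl}cyclobutane-1-carboxylate (C1-aryl and C4-amide on one face, C2-ester and C3-aryl on the other)
Conditions: Pd(OAc)2 (15 mol %), Ag2CO3, PivOH, t-BuOH, 75 °C
Reagents that add atoms: none
Why: Auxiliary-directed Pd(II)/Pd(IV) β-C(sp3)–H arylation, well established for cyclobutanecarboxamides of this anilide: the fused palladacycle can only engage a C–H bond cis to the C4 amide, the secondary C1–H is palladated in preference to the tertiary benzylic C3–H, and C–C bond formation with retention places the aryl on C1 cis to the C4 acyl and trans to the C2 ester.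

Step 6
Reactants: 11 rac-methyl 2,4-bis(3,4-dimethoxyphenyl)-3-{[2-(methylsulfanyl)phenyl]carbamoyl}cyclobutane-1-carboxylate
Product: 12 N-Boc derivative of 11 (same relative configuration)
Conditions: Boc2O, DMAP, MeCN, rt
Reagents that add atoms: di-tert-butyl dicarbonate, CC(C)(C)OC(=O)OC(=O)OC(C)(C)C
Why: DMAP-catalysed N-acylation of the secondary anilide with Boc2O, the usual activation of directing-group amides, twists the amide out of conjugation without touching a stereocentre.

Step 7
Reactants: 12 N-Boc derivative of 11
Product: 13 (1α,2α,3β,4β)-2,4-bis(3,4-dimethoxyphenyl)cyclobutane-1,3-dicarboxylic acid (centrosymmetric, achiral)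
Conditions: LiOH, 30% H2O2, THF/H2O, 0 °C → rt; Na2SO3; 1 M HCl
Reagents that add atoms: hydrogen peroxide, OO; lithium hydroxide, [Li+].[OH-]
Why: Hydroperoxide cleavage of the N-Boc amide at the acyl carbon together with ester saponification; C2 and C4 should hold because the trans-1,3-diacyl (α-truxillic) arrangement is the more stable of the two that enolisation could interconvert.

Step 8
Reactants: 13 (1α,2α,3β,4β)-2,4-bis(3,4-dimethoxyphenyl)cyclobutane-1,3-dicarboxylic acid; 14 5,6-dihydropyridin-2(1H)-one
Product: 17 1,1′-{[(1α,2α,3β,4β)-2,4-bis(3,4-dimethoxyphenyl)cyclobutane-1,3-diyl]dicarbonyl}bis(5,6-dihydropyridin-2(1H)-one), the target, via (1α,2α,3β,4β)-2,4-bis(3,4-dimethoxyphenyl)cyclobutane-1,3-dicarbonyl dichloride 15 (not isolated), via lithium 6-oxo-3,6-dihydropyridin-1(2H)-ide 16 (not isolated)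
Conditions: (COCl)2, DMF (cat.), CH2Cl2, 0 °C → rt, evaporate; 14 (2.2 equiv), n-BuLi, THF, −78 °C; then 15 in THF, −78 → 0 °C
Reagents that add atoms: none
Why: Vilsmeier-catalysed acid chloride formation and N-acylation of a preformed lithium lactamide, the standard entry to N-acyl-5,6-dihydropyridin-2(1H)-ones; the absence of amine base at −78 °C avoids ketene formation, so C2 and C4 are not scrambled and the conjugated lactam alkene is left alone.

Compound list
1 | methyl coumalate (methyl 2-oxo-2H-pyran-5-carboxylate) | COC(=O)C1=COC(=O)C=C1 | starting material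
2 | methyl 3-oxo-2-oxabicyclo[2.2.0]hex-5-ene-6-carboxylate (racemic, cis-fused) | COC(=O)C1=C[C@H]2C(=O)O[C@@H]12 | intermediate
3 | 4-bromo-1,2-dimethoxybenzene | COc1ccc(Br)cc1OC | starting material
4 | 3,4-dimethoxyphenyllithium | [Li]c1ccc(OC)c(OC)c1 | intermediate
5 | lithium bis(3,4-dimethoxyphenyl)cuprate | [Li+].COc1ccc([Cu-]c2ccc(OC)c(OC)c2)cc1OC | intermediate
6 | rac-trans-4-(3,4-dimethoxyphenyl)-3-(methoxycarbonyl)cyclobut-2-ene-1-carboxylic acid | COC(=O)C1=C[C@H](C(O)=O)[C@H]1c2ccc(OC)c(OC)c2 | intermediate
7 | rac-2-(3,4-dimethoxyphenyl)-3-(methoxycarbonyl)cyclobutane-1-carboxylic acid (aryl trans to CO2H, CO2Me cis to aryl) | COC(=O)[C@H]1C[C@H](C(O)=O)[C@H]1c2ccc(OC)c(OC)c2 | intermediate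
8 | 2-(methylsulfanyl)aniline | CSc1ccccc1N | starting material
9 | rac-methyl 2-(3,4-dimethoxyphenyl)-3-{[2-(methylsulfanyl)phenyl]carbamoyl}cyclobutane-1-carboxylate (ester cis, amide trans to aryl) | COC(=O)[C@H]1C[C@H](C(=O)Nc2ccccc2SC)[C@H]1c1ccc(OC)c(OC)c1 | intermediate
10 | 4-iodo-1,2-dimethoxybenzene | COc1ccc(I)cc1OC | starting material
11 | rac-methyl 2,4-bis(3,4-dimethoxyphenyl)-3-{[2-(methylsulfanyl)phenyl]carbamoyl}cyclobutane-1-carboxylate (C1-aryl/C4-amide cis; C2-ester/C3-aryl cis; aryls trans; acyls trans) | COC(=O)[C@H]1[C@H](c2ccc(OC)c(OC)c2)[C@H](C(=O)Nc2ccccc2SC)[C@H]1c1ccc(OC)c(OC)c1 | intermediate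
12 | rac-methyl 3-{(tert-butoxycarbonyl)[2-(methylsulfanyl)phenyl]carbamoyl}-2,4-bis(3,4-dimethoxyphenyl)cyclobutane-1-carboxylate (configuration as 11) | COC(=O)[C@H]1[C@H](c2ccc(OC)c(OC)c2)[C@H](C(=O)N(C(=O)OC(C)(C)C)c2ccccc2SC)[C@H]1c1ccc(OC)c(OC)c1 | intermediate
13 | (1α,2α,3β,4β)-2,4-bis(3,4-dimethoxyphenyl)cyclobutane-1,3-dicarboxylic acid (achiral) | OC(=O)[C@H]1[C@H](c2ccc(OC)c(OC)c2)[C@H](C(O)=O)[C@H]1c1ccc(OC)c(OC)c1 | intermediate
14 | 5,6-dihydropyridin-2(1H)-one | O=C1C=CCCN1 | starting material
15 | (1α,2α,3β,4β)-2,4-bis(3,4-dimethoxyphenyl)cyclobutane-1,3-dicarbonyl dichloride | ClC(=O)[C@H]1[C@H](c2ccc(OC)c(OC)c2)[C@H](C(Cl)=O)[C@H]1c1ccc(OC)c(OC)c1 | intermediate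
16 | lithium 6-oxo-3,6-dihydropyridin-1(2H)-ide (N-lithio lactam) | [Li]N1CCC=CC1=O | intermediate
17 | 1,1′-{[(1α,2α,3β,4β)-2,4-bis(3,4-dimethoxyphenyl)cyclobutane-1,3-diyl]dicarbonyl}bis(5,6-dihydropyridin-2(1H)-one) (CNP0199212.1, achiral) | COc1ccc([C@H]2[C@H](C(=O)N3CCC=CC3=O)[C@H](c3ccc(OC)c(OC)c3)[C@H]2C(=O)N2CCC=CC2=O)cc1OC | target

Total step count: 8. Longest linear sequence: 8 steps (1 → 17).

Steps most likely to fail

Step 2.
- What may go wrong:
  - attack at the β-lactone carbonyl instead of C3;
  - a second conjugate addition of cuprate to the new C1=C2 enoate, which would load C1 from the wrong face;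
  - thermal reversion of 2 before it reacts;
  - conrotatory opening of the aryl cyclobutene to a dienoic acid during work-up.
- Fallback, setting out from 2: the cold photolysate is hydrogenated directly (H2, Pt/C, CH2Cl2, 0–5 °C). Saturation from the convex face with C1–O hydrogenolysis gives cis-3-(methoxycarbonyl)cyclobutane-1-carboxylic acid F1.
- EDC coupling with 8 gives methyl cis-3-{[2-(methylsulfanyl)phenyl]carbamoyl}cyclobutane-1-carboxylate F2.
- Directed mono-arylation with 10 (Pd(OAc)2, Ag2CO3, PivOH, HFIP) gives rac-methyl all-cis-2-(3,4-dimethoxyphenyl)-3-{[2-(methylsulfanyl)phenyl]carbamoyl}cyclobutane-1-carboxylate F3.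
- Base epimerisation at the amide-bearing carbon (LiOt-Bu, toluene) relieves the all-cis strain, and the sequence comes back to the route at 9.
- Both aryl groups are then installed by C–H arylation, and no cyclobutene is ever handled.

Step 3.
- What may go wrong: poor facial selectivity if the carboxyl hinders its own face as much as the aryl hinders the other; alkene migration on the metal; ring opening while the reduction is slow.
- Fallback, setting out from 6: the alkene is reduced without regard to face (Pt/C or diimide at 0 °C). This gives 7 mixed with its C2 epimer, rac-2-(3,4-dimethoxyphenyl)-3-(methoxycarbonyl)cyclobutane-1-carboxylic acid with the ester trans to the aryl F4.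
- The unseparated mixture is converted into the carboxylate/ester-enolate dianion (LDA, 2.2 equiv, THF, −78 °C) and protonated kinetically with a bulky phenol.
- C2 is then a single trigonal carbon whose only neighbouring stereocentre is the aryl-bearing C3. The proton should therefore arrive anti to the aryl and turn the ester cis to it, and the fallback comes back at 7.

Step 5.
- What may go wrong: slow palladation of the crowded C1 methylene; competing ortho-palladation of the electron-rich aryl ring; catalyst deactivation; epimerisation of the cis ester at C2 on prolonged heating.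
- Fallback, setting out from 7: the auxiliary is omitted and the native carboxylate directs the arylation. Ligand-enabled free-acid β-C(sp3)–H arylation is used: Pd(OAc)2, pyridine–pyridone or mono-N-protected amino acid ligand, Ag2CO3, 10, HFIP, 80–100 °C.
- This gives rac-2,4-bis(3,4-dimethoxyphenyl)-3-(methoxycarbonyl)cyclobutane-1-carboxylic acid F5.
- Saponification of F5 (LiOH, THF/MeOH/H2O) comes back to the route at 13.
- This variant is shorter, but the weaker coordination makes it less certain, so it is held in reserve.

Further compounds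
F1 | step 2 | cis-3-(methoxycarbonyl)cyclobutane-1-carboxylic acid | COC(=O)[C@@H]1C[C@H](C(O)=O)C1
F2 | step 2 | methyl cis-3-{[2-(methylsulfanyl)phenyl]carbamoyl}cyclobutane-1-carboxylate | COC(=O)[C@@H]1C[C@H](C(=O)Nc2ccccc2SC)C1
F3 | step 2 | rac-methyl all-cis-2-(3,4-dimethoxyphenyl)-3-{[2-(methylsulfanyl)phenyl]carbamoyl}cyclobutane-1-carboxylate | COC(=O)[C@H]1C[C@@H](C(=O)Nc2ccccc2SC)[C@H]1c1ccc(OC)c(OC)c1
F4 | step 3 | rac-2-(3,4-dimethoxyphenyl)-3-(methoxycarbonyl)cyclobutane-1-carboxylic acid, C2 epimer of 7 (ester trans to aryl, cis-1,3 to CO2H) | COC(=O)[C@@H]1C[C@H](C(O)=O)[C@H]1c2ccc(OC)c(OC)c2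
F5 | step 5 | rac-2,4-bis(3,4-dimethoxyphenyl)-3-(methoxycarbonyl)cyclobutane-1-carboxylic acid (C1-aryl/C4-CO2H cis; C2-ester/C3-aryl cis) | COC(=O)[C@H]1[C@H](c2ccc(OC)c(OC)c2)[C@H](C(O)=O)[C@H]1c1ccc(OC)c(OC)c1
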